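**Plan**

1. Retrosynthesis: the phenol O–CH3 bond and the ring A C–CHO bond are cut first (CHO back to C–SiEt3). Then the two bonds that tie ring A into the seven-membered dioxepinone ring B are cut together: the aryl–C(=O) bond and the diaryl ether C–O bond.
2. This leaves an aryne of ring A and the five-membered cyclic carbonate of the ring C catechol. The enabling feature is that the ether carbon and the lactone-bearing carbon of ring A are neighbours and that O6 and O7 of ring C are vicinal, so ring B is a catechol carbonate enlarged by two adjacent ring A carbons.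
3. Forward, ring A: 3-methoxy-5-methylphenol is carbamoylated, ortho-silylated twice in one flask (SiEt3 at the future formyl carbon, SiMe3 at the future lactone carbon) and converted into the triflate.
4. Forward, rings C and D: the pyranone ring D is annulated onto a trioxygenated toluene, the catechol is unveiled and tied into the carbonate (temporary ring).
5. Union: fluoride-triggered aryne insertion into the carbonate closes ring B; ipso-formylation then exchanges SiEt3 for CHO and BCl3 frees the phenol.
6. Stereochemistry: the target has no stereocentre; only regiochemistry has to be controlled (silyl and methyl flanking the aryne; O7 para to the ring D ketone).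

Key step: step 8

Remark: chroman-4-one locants (O1, C4 ketone, C5–CH3, O6, O7, C8–H) are used for rings C and D; compounds 1, 11 and 14 are taken as purchasable.

**Route**

Step 1
Reactants: 1 3-methoxy-5-methylphenol
Product: 2 3-methoxy-5-methylphenyl N-isopropylcarbamate
Conditions: i-PrNCO, Et3N (cat.), CH2Cl2, rt
Reagents that add atoms: isopropyl isocyanate, CC(C)N=C=O
Why: Base-catalysed addition of the phenol to the isocyanate (carbamoylation) should give the N-isopropyl carbamate, a directing group that is removable later under mild base.

Step 2
Reactants: 2 3-methoxy-5-methylphenyl N-isopropylcarbamate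
Product: 8 3-methoxy-5-methyl-2-(triethylsilyl)-6-(trimethylsilyl)phenyl N-isopropylcarbamate, via N-silyl carbamate 3 (not isolated), via first aryllithium 4 (not isolated), via N-silyl arylsilane 5 (not isolated), via second aryllithium 6 (not isolated), via N-silyl bis-silane 7 (not isolated)
Conditions: TBSOTf, TMEDA, Et2O, 0 °C to rt; n-BuLi, TMEDA, −78 °C; Et3SiCl, −78 °C to rt; s-BuLi, TMEDA, −78 °C; Me3SiCl, −78 °C to rt; aq. NaHSO4
Reagents that add atoms: chlorotriethylsilane, CC[Si](Cl)(CC)CC; chlorotrimethylsilane, C[Si](C)(C)Cl
Why: Iterated directed ortho-metalation on one N-silylated carbamate: the first lithiation should go to the carbon between the carbamate and methoxy groups (cooperative direction) and is trapped by Et3SiCl, the second, with the stronger base, should go to the only remaining position ortho to the carbamate (between it and the methyl group) and is trapped by Me3SiCl, and the N–Si bond is cleaved only in the final aqueous work-up, so the transient N-protection is installed once and serves both metalations.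

Step 3
Reactants: 8 3-methoxy-5-methyl-2-(triethylsilyl)-6-(trimethylsilyl)phenyl N-isopropylcarbamate
Product: 10 3-methoxy-5-methyl-2-(triethylsilyl)-6-(trimethylsilyl)phenyl trifluoromethanesulfonate, via phenol 9 (not isolated)
Conditions: Et2NH, DBU, MeCN, 40 °C; then PhNTf2, rt to 40 °C
Reagents that add atoms: N-phenylbis(trifluoromethanesulfonimide), O=S(=O)(N(c1ccccc1)S(=O)(=O)C(F)(F)F)C(F)(F)F
Why: E1cB cleavage of the N–H carbamate by DBU (the isocyanate is trapped by Et2NH) should free the phenoxide, which is triflated in the same flask, the standard one-pot route to ortho-silyl aryl triflates.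

Step 4
Reactants: 11 1,2-dimethoxy-3-methylbenzene
Product: 13 3,4-dimethoxy-5-methylphenol, via arylboronate 12 (not isolated)
Conditions: B2pin2, [Ir(OMe)(cod)]2 (cat.), dtbpy (cat.), THF, 80 °C; then KHSO5 (as Oxone, 2KHSO5·KHSO4·K2SO4), acetone/H2O, rt
Reagents that add atoms: potassium peroxymonosulfate (active salt of Oxone), [K+].[O-]S(=O)(=O)OO
Why: Sterically controlled iridium-catalysed C–H borylation should select the only ring C–H without an ortho substituent (meta to CH3 and to OCH3), and oxidation of the C–B bond in the same flask gives the phenol.

Step 5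
Reactants: 13 3,4-dimethoxy-5-methylphenol; 14 3-methylbut-2-enoic acid
Product: 15 6,7-dimethoxy-2,2,5-trimethylchroman-4-one
Conditions: P2O5/MeSO3H (Eaton's reagent), 70 °C
Reagents that add atoms: none
Why: Friedel–Crafts acylation by the activated acid at the carbon ortho to OH and para to the 3-methoxy group (the carbon between OH and OCH3 has no para oxygen and is less activated), followed by intramolecular oxa-Michael addition of the phenol to the enone, should close ring D.

Step 6
Reactants: 15 6,7-dimethoxy-2,2,5-trimethylchroman-4-one
Product: 17 6,7-dihydroxy-2,2,5-trimethylchroman-4-one, via bromoboronate 16 (not isolated)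
Conditions: BBr3, CH2Cl2, −78 °C to rt; then H2O
Reagents that add atoms: none
Why: Lewis acid ether cleavage by BBr3 should remove both methyl groups, while the ring D ether oxygen, a vinylogous ester oxygen conjugated to the ketone, is far less basic and should stay intact.

Step 7
Reactants: 17 6,7-dihydroxy-2,2,5-trimethylchroman-4-one
Product: 18 cyclic carbonate of catechol 17 (6,6,9-trimethyl-6,7-dihydro-8H-[1,3]dioxolo[4,5-g]chromene-2,8-dione)
Conditions: 1,1'-carbonyldiimidazole, THF, rt, under N2
Reagents that add atoms: 1,1'-carbonyldiimidazole, O=C(n1ccnc1)n1ccnc1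
Why: Double O-acylation of the vicinal diol by the phosgene equivalent should close the five-membered cyclic carbonate, the temporary ring that carries the future lactone carbon.

Step 8
Reactants: 10 3-methoxy-5-methyl-2-(triethylsilyl)-6-(trimethylsilyl)phenyl trifluoromethanesulfonate; 18 cyclic carbonate of catechol 17
Product: 21 triethylsilyl depsidone (mollicellin B methyl ether with SiEt3 in place of CHO), via aryne 19 (not isolated), via fluoroformate phenoxide 20 (not isolated)
Conditions: CsF, 18-crown-6 (cat.), THF, 50 °C, slow addition of 10, strictly dry
Reagents that add atoms: none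
Why: Proposed new method: fluoride removes the trimethylsilyl group of 10 (the bulkier triethylsilyl group is spared) with loss of triflate to give aryne 19, and it also opens the reactive aryl carbonate 18 reversibly to fluoroformate phenoxide 20, in which the more acidic O7 (para to the ring D ketone) is the phenoxide and the hindered O6 keeps the acyl group. The phenoxide should add to the aryne carbon next to silicon, because the electropositive silyl group widens the internal angle at that carbon (aryne distortion) and the methyl group on the other flank shields the alternative carbon, so the aryl anion arises next to the methyl group. This anion attacks the fluoroformate carbonyl in a 7-exo-trig closure, which forms the aryl–C(=O) bond and ring B, and the expelled fluoride re-enters the cycle. The closest known reaction types are the annulation of arynes with salicylates to xanthones (phenoxide addition, then intramolecular acyl substitution, one ring atom fewer) and the ring expansion of cyclic ureas by aryne insertion into the N–C(=O) bond. No stereocentre is formed; the step needs discrimination between the two silyl groups, arylation of O7 and not O6, and attack ortho to silicon, secured respectively by silyl size, by phenoxide stability and sterics, and by the silyl/methyl pair beside the triple bond. THF is preferred to MeCN so that the aryl anion is acylated and not protonated.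

Step 9
Reactants: 21 triethylsilyl depsidone
Product: 23 mollicellin B methyl ether, via chloro ether 22 (not isolated)
Conditions: Cl2CHOMe, TiCl4, CH2Cl2, −78 to 0 °C; then H2O
Reagents that add atoms: dichloromethyl methyl ether, COC(Cl)Cl; water, O
Why: Rieche formylation run as an electrophilic ipso-substitution of the arylsilane: the oxocarbenium ion should attack the silicon-bearing carbon (activated by the ortho methoxy and aryloxy groups and by β-silicon stabilisation of the arenium ion), Et3SiCl is lost, and the chloro ether is hydrolysed to the aldehyde on work-up.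

Step 10
Reactants: 23 mollicellin B methyl ether
Product: 25 mollicellin B, via aryloxydichloroborane 24 (not isolated)
Conditions: BCl3, CH2Cl2, −78 to 0 °C; then H2O
Reagents that add atoms: none
Why: Chelation-assisted demethylation: BCl3 held between the formyl oxygen and the ortho methoxy oxygen should cleave that methyl ether selectively, leaving lactone, diaryl ether and ring D untouched.

**Compound list**

1 | 3-methoxy-5-methylphenol | COc1cc(C)cc(O)c1 | starting material
2 | 3-methoxy-5-methylphenyl N-isopropylcarbamate | COc1cc(C)cc(OC(=O)NC(C)C)c1 | intermediate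
3 | N-(tert-butyldimethylsilyl) derivative of 2 (formed in the flask) | COc1cc(C)cc(OC(=O)N(C(C)C)[Si](C)(C)C(C)(C)C)c1 | intermediate
4 | aryllithium of 3, lithium between the carbamate and methoxy groups (formed in the flask) | COc1cc(C)cc(OC(=O)N(C(C)C)[Si](C)(C)C(C)(C)C)c1[Li] | intermediate
5 | 3-methoxy-5-methyl-2-(triethylsilyl)phenyl N-(tert-butyldimethylsilyl)-N-isopropylcarbamate (formed in the flask) | COc1cc(C)cc(OC(=O)N(C(C)C)[Si](C)(C)C(C)(C)C)c1[Si](CC)(CC)CC | intermediate
6 | aryllithium of 5, lithium between the carbamate and methyl groups (formed in the flask) | COc1cc(C)c([Li])c(OC(=O)N(C(C)C)[Si](C)(C)C(C)(C)C)c1[Si](CC)(CC)CC | intermediate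
7 | N-(tert-butyldimethylsilyl) derivative of 8 (formed in the flask) | COc1cc(C)c([Si](C)(C)C)c(OC(=O)N(C(C)C)[Si](C)(C)C(C)(C)C)c1[Si](CC)(CC)CC | intermediate
8 | 3-methoxy-5-methyl-2-(triethylsilyl)-6-(trimethylsilyl)phenyl N-isopropylcarbamate | COc1cc(C)c([Si](C)(C)C)c(OC(=O)NC(C)C)c1[Si](CC)(CC)CC | intermediate
9 | 3-methoxy-5-methyl-2-(triethylsilyl)-6-(trimethylsilyl)phenol (formed in the flask) | COc1cc(C)c([Si](C)(C)C)c(O)c1[Si](CC)(CC)CC | intermediate
10 | 3-methoxy-5-methyl-2-(triethylsilyl)-6-(trimethylsilyl)phenyl trifluoromethanesulfonate (aryne precursor) | COc1cc(C)c([Si](C)(C)C)c(OS(=O)(=O)C(F)(F)F)c1[Si](CC)(CC)CC | intermediate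
11 | 1,2-dimethoxy-3-methylbenzene (2,3-dimethoxytoluene) | COc1cccc(C)c1OC | starting material
12 | 2-(3,4-dimethoxy-5-methylphenyl)-4,4,5,5-tetramethyl-1,3,2-dioxaborolane (formed in the flask) | COc1cc(B2OC(C)(C)C(C)(C)O2)cc(C)c1OC | intermediate
13 | 3,4-dimethoxy-5-methylphenol | COc1cc(O)cc(C)c1OC | intermediate
14 | 3-methylbut-2-enoic acid | CC(C)=CC(O)=O | starting material
15 | 6,7-dimethoxy-2,2,5-trimethylchroman-4-one | COc1cc2OC(C)(C)CC(=O)c2c(C)c1OC | intermediate
16 | cyclic B-bromo boronate of catechol 17 (formed in the flask) | BrB1Oc2cc3OC(C)(C)CC(=O)c3c(C)c2O1 | intermediate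
17 | 6,7-dihydroxy-2,2,5-trimethylchroman-4-one | Oc1cc2OC(C)(C)CC(=O)c2c(C)c1O | intermediate
18 | cyclic carbonate of 17 (6,6,9-trimethyl-6,7-dihydro-8H-[1,3]dioxolo[4,5-g]chromene-2,8-dione) | O=C1Oc2cc3OC(C)(C)CC(=O)c3c(C)c2O1 | intermediate
19 | 4-methoxy-6-methyl-3-(triethylsilyl)-1,2-didehydrobenzene (aryne, formed in the flask) | CC1=CC(OC)=C([Si](CC)(CC)CC)C#C1 | intermediate
20 | cesium 6-(fluorocarbonyloxy)-2,2,5-trimethyl-4-oxochroman-7-olate (formed in the flask) | [Cs+].[O-]c1cc2OC(C)(C)CC(=O)c2c(C)c1OC(F)=O | intermediate
21 | triethylsilyl depsidone: mollicellin B methyl ether with SiEt3 at the ring A carbon between the methoxy-bearing and the ether-bearing carbon | Cc1cc(OC)c([Si](CC)(CC)CC)c2c1C(=O)Oc1c(cc3c(c1C)C(=O)CC(C)(C)O3)O2 | intermediate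
22 | chloro(methoxy)methyl depsidone (racemic, formed in the flask) | Cc1cc(OC)c(C(Cl)OC)c2c1C(=O)Oc1c(cc3c(c1C)C(=O)CC(C)(C)O3)O2 | intermediate
23 | mollicellin B methyl ether (ring A methoxy aldehyde) | Cc1cc(OC)c(C=O)c2c1C(=O)Oc1c(cc3c(c1C)C(=O)CC(C)(C)O3)O2 | intermediate
24 | aryloxydichloroborane of mollicellin B (formed in the flask) | Cc1cc(OB(Cl)Cl)c(C=O)c2c1C(=O)Oc1c(cc3c(c1C)C(=O)CC(C)(C)O3)O2 | intermediate
25 | mollicellin B | Cc1cc(O)c(C=O)c2c1C(=O)Oc1c(cc3c(c1C)C(=O)CC(C)(C)O3)O2 | target

**Count and risks**

Total step count: 10. Longest linear sequence: 7 steps (steps 4–7, then 8–10).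

Steps most likely to fail:

1. Step 8 (proposed new method). The aryl anion may be protonated before it is acylated. The phenoxide may add at the aryne carbon remote from silicon. Fluoride may remove the triethylsilyl group in place of the trimethylsilyl group. The ring-opened phenoxide may stay too dilute to intercept the aryne.
Fallback (known chemistry; sets out from catechol 17, returns at 23): purchased 1-fluoro-3-methoxy-5-methylbenzene is lithiated between F and OCH3 (n-BuLi, THF, −78 °C) and quenched with DMF to give 2-fluoro-6-methoxy-4-methylbenzaldehyde F1. Bromination para to the methoxy group (NBS, MeCN) should give 3-bromo-2-fluoro-6-methoxy-4-methylbenzaldehyde F2. Nucleophilic aromatic substitution of the fluoride (ortho to CHO) by the more acidic O7–H of 17 (K2CO3, DMF, 80 °C) should give bromo diaryl ether F3, in which O6–H stays free. Palladium-catalysed carbonylative lactonisation (Pd(OAc)2, Xantphos, CO, Et3N, toluene, 100 °C) then closes ring B through CO insertion and acylation of O6 and delivers 23 directly.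

2. Step 9. Protodesilylation by adventitious acid, or electrophilic attack at C8–H of ring C or at the ring A C–H next to the methyl group, may compete with ipso-substitution.
Fallback (sets out from 21, returns at 23): ipso-iododesilylation with ICl (CH2Cl2, 0 °C) should give the iodo depsidone F4, and palladium-catalysed reductive carbonylation of the aryl iodide (Pd(PPh3)4, CO, Bu3SnH, THF, 50 °C) converts it into aldehyde 23.

3. Step 3. O-Sulfonylation of the doubly ortho-silylated phenoxide may be too slow, with competing loss of a silyl group under the basic conditions.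
Fallback (sets out from 8, returns at aryne 19 inside step 8): the carbamate is cleaved alone (Et2NH, DBU, MeCN) and phenol 9 is isolated. In the key step, 9 is combined with carbonate 18, nonafluorobutanesulfonyl fluoride and Cs2CO3/18-crown-6. The small S–F electrophile should sulfonylate the hindered phenoxide to the aryl nonaflate F5 in the flask, and the fluoride released triggers loss of the trimethylsilyl group, so that aryne 19 is generated without an isolated triflate.

**Further compounds**

F1 | step 8 | 2-fluoro-6-methoxy-4-methylbenzaldehyde | COc1cc(C)cc(F)c1C=O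
F2 | step 8 | 3-bromo-2-fluoro-6-methoxy-4-methylbenzaldehyde | COc1cc(C)c(Br)c(F)c1C=O
F3 | step 8 | 7-(2-bromo-6-formyl-5-methoxy-3-methylphenoxy)-6-hydroxy-2,2,5-trimethylchroman-4-one | COc1cc(C)c(Br)c(Oc2cc3OC(C)(C)CC(=O)c3c(C)c2O)c1C=O
F4 | step 9 | iodo depsidone (21 with I in place of SiEt3) | Cc1cc(OC)c(I)c2c1C(=O)Oc1c(cc3c(c1C)C(=O)CC(C)(C)O3)O2
F5 | step 3 | 3-methoxy-5-methyl-2-(triethylsilyl)-6-(trimethylsilyl)phenyl nonafluorobutanesulfonate | COc1cc(C)c([Si](C)(C)C)c(OS(=O)(=O)C(F)(F)C(F)(F)C(F)(F)C(F)(F)F)c1[Si](CC)(CC)CC
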